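## Retrosynthetic overview
- The four C–Br bonds ortho and para to the two free OH groups are removed first. They are installed together in the last step on 3-bromo-2-(2-hydroxyphenoxy)phenol. The fifth Br (meta to OH, next to the ether O) cannot be directed and is bought in.
- The key disconnection is the diaryl ether C–O bond: a catechol O–H adds to the carbene carbon of the bromo ortho-quinone diazide of ring B. The former C–N carbon fixes the ether position, and the quinone oxygen becomes the ring B phenol.
- The diazide comes from 2-amino-3-bromophenol by diazotisation.
- No ring is built. Ring B (aminophenol) and ring A (catechol) are bought as benzene rings and joined in step 2. Ring B is dearomatised in step 1 and rearomatised in step 2.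

Assumption: the target has no stereocentre and no isolable stereoaxis (the diaryl ether rotates freely), so it is achiral and the route has no configuration to set.

## Route

Step 1
Reactants: 1 2-amino-3-bromophenol
Product: 3 5-bromo-6-diazocyclohexa-2,4-dien-1-one, via 2-bromo-6-hydroxybenzenediazonium chloride 2 (not isolated)
Conditions: NaNO2 (1.05 equiv), 2 M aq HCl, 0 °C; then NaHCO3 to pH 7, brine, CH2Cl2 extraction, 0 °C, dark
Reagents that add atoms: sodium nitrite [Na+].[O-]N=O; hydrogen chloride Cl (supplies only the chloride counter-ion of 2)
Why: This is a diazotisation of an ortho-aminophenol, and the acidic OH of the diazonium ion (pKa about 4) is deprotonated at pH 7 to give the neutral, extractable ortho-quinone diazide; no stereocentre is formed.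

Step 2
Reactants: 3 5-bromo-6-diazocyclohexa-2,4-dien-1-one; 4 catechol (benzene-1,2-diol)
Product: 5 3-bromo-2-(2-hydroxyphenoxy)phenol
Conditions: Rh2(OAc)4 (1 mol %), 4 (5 equiv), ClCH2CH2Cl, 60 °C, 3 added over 2 h, dark, Ar; excess 4 washed out with water
Reagents that add atoms: none
Why: Proposed new method: dirhodium-catalysed quinoid-carbene O–H insertion of a monocyclic, halogenated ortho-quinone diazide into an unprotected catechol to give a 2,2'-dihydroxydiaryl ether; Rh2(OAc)4 attacks the diazo carbon of 3 and expels N2 to give an electrophilic rhodium quinoid carbene at the carbon flanked by C=O and C–Br, a catechol oxygen adds to give an oxonium ylide, and the proton is relayed by the neighbouring catechol OH to the carbonyl oxygen, so ring B rearomatises and the catalyst is released; rearomatisation makes the step irreversible, the former C–N carbon fixes the site of the new C–O bond, symmetric catechol in excess rules out regioisomers and suppresses double insertion, no low-valent metal is present to insert into C–Br, and 60 °C in the dark stays below the onset of Wolff ring contraction; closest known reaction type: rhodium-carbene O–H insertion of alpha-diazocarbonyl compounds into phenols and of benzo-fused diazonaphthoquinones into alcohols; no stereocentre is formed.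

Step 3
Reactants: 5 3-bromo-2-(2-hydroxyphenoxy)phenol
Product: 6 3,4,6-tribromo-2-(3,5-dibromo-2-hydroxyphenoxy)phenol
Conditions: Br2 (4.0 equiv), AcOH, 15 °C to rt, 3 h; poured into water, filtered, recrystallised
Reagents that add atoms: bromine BrBr
Why: This is electrophilic aromatic bromination of phenols, in which each free OH outranks the aryloxy group and directs Br to its own open ortho and para positions (exactly four sites), while the three remaining C–H bonds are meta to OH on rings that are by then deactivated; no stereocentre is formed.

## Compound list
1 | 2-amino-3-bromophenol | Nc1c(O)cccc1Br | starting material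
2 | 2-bromo-6-hydroxybenzenediazonium chloride | Oc1cccc(Br)c1[N+]#N.[Cl-] | intermediate
3 | 5-bromo-6-diazocyclohexa-2,4-dien-1-one (3-bromo-2-diazoniophenolate) | O=C1C=CC=C(Br)C1=[N+]=[N-] | intermediate
4 | catechol (benzene-1,2-diol) | Oc1ccccc1O | starting material
5 | 3-bromo-2-(2-hydroxyphenoxy)phenol | Oc1ccccc1Oc1c(O)cccc1Br | intermediate
6 | 3,4,6-tribromo-2-(3,5-dibromo-2-hydroxyphenoxy)phenol | Oc1c(Br)cc(Br)cc1Oc1c(O)c(Br)cc(Br)c1Br | target

Total step count: 3
Longest linear sequence: 3 (1 to 3 to 5 to 6; catechol 4 enters as bought)

## Steps most likely to fail

**Step 2 (the proposed new step).** The risks are Wolff ring contraction, C–H attack on the catechol ring, azo coupling, and further insertion into the phenols of 5. The fallback uses known chemistry only; it sets out from 4 and comes back at 5.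
- Catechol 4 (3 equiv) is arylated with commercial 3-bromo-2-fluorobenzaldehyde (O=Cc1cccc(Br)c1F) by formyl-activated SNAr (K2CO3, DMF, 90 °C, Ar). This gives 3-bromo-2-(2-hydroxyphenoxy)benzaldehyde F1.
- Baeyer–Villiger oxidation with mCPBA in CH2Cl2 gives 3-bromo-2-(2-hydroxyphenoxy)phenyl formate F2.
- F2 is cleaved in the same flask with NaOH in MeOH/H2O and acidified to give 5.
- These two operations replace steps 1 and 2, so the total stays at three steps.

**Step 3.** The risks are under- and over-brominated congeners that are hard to separate, and oxidation of the bis-phenol by Br2. The fallback splits the four brominations into two exhaustive dibrominations, each on the only activated ring present. It sets out from 4 and comes back at 6.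
- Compound 4 is converted into aldehyde F1 as described above.
- Br2 (2 equiv, AcOH) brominates only the phenolic ring A, because ring B is switched off by its formyl group. This gives 3-bromo-2-(3,5-dibromo-2-hydroxyphenoxy)benzaldehyde F3.
- mCPBA gives 3-bromo-2-(3,5-dibromo-2-hydroxyphenoxy)phenyl formate F4.
- Hydrolysis with NaOH gives 3-bromo-2-(3,5-dibromo-2-hydroxyphenoxy)phenol F5.
- A second Br2 treatment (2 equiv, AcOH) fills the ortho and para positions of the newly exposed ring B phenol and gives 6.

**Step 1.** The risks are loss of the polar, light- and heat-sensitive diazide 3 on neutralisation, extraction or concentration. The fallback avoids the carbene precursor altogether. It sets out from 1 and comes back at 5.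
- The diazonium chloride 2 is made as in step 1 but is treated with KI instead of base (iodo-dediazoniation). This gives 3-bromo-2-iodophenol F6.
- O-methylation (MeI, K2CO3, acetone) gives 1-bromo-2-iodo-3-methoxybenzene F7.
- Ligand-accelerated Ullmann coupling with guaiacol (COc1ccccc1O) uses CuI (10 mol %), picolinic acid (20 mol %), K3PO4, DMSO, 90 °C. It takes the C–I bond in preference to C–Br and gives 1-bromo-3-methoxy-2-(2-methoxyphenoxy)benzene F8.
- BBr3 (CH2Cl2, −78 °C to rt) removes both methyl groups and gives 5.

Handling notes: keep 3 cold, dark and in solution. Never heat 5, 6 or F5 with base or copper salts, because ring closure to brominated dibenzodioxins would become possible.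

## Further compounds
F1 | step 2 | 3-bromo-2-(2-hydroxyphenoxy)benzaldehyde | O=Cc1cccc(Br)c1Oc1ccccc1O
F2 | step 2 | 3-bromo-2-(2-hydroxyphenoxy)phenyl formate | O=COc1cccc(Br)c1Oc1ccccc1O
F3 | step 3 | 3-bromo-2-(3,5-dibromo-2-hydroxyphenoxy)benzaldehyde | O=Cc1cccc(Br)c1Oc1cc(Br)cc(Br)c1O
F4 | step 3 | 3-bromo-2-(3,5-dibromo-2-hydroxyphenoxy)phenyl formate | O=COc1cccc(Br)c1Oc1cc(Br)cc(Br)c1O
F5 | step 3 | 3-bromo-2-(3,5-dibromo-2-hydroxyphenoxy)phenol | Oc1cccc(Br)c1Oc1cc(Br)cc(Br)c1O
F6 | step 1 | 3-bromo-2-iodophenol | Oc1cccc(Br)c1I
F7 | step 1 | 1-bromo-2-iodo-3-methoxybenzene | COc1cccc(Br)c1I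
F8 | step 1 | 1-bromo-3-methoxy-2-(2-methoxyphenoxy)benzene | COc1ccccc1Oc1c(OC)cccc1Br
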